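Atom numbering used for every tetralin below: C1 = ArCH, C2 and C3 = the carbons that carry CH2OH, C4 = benzylic CH2, ring A = C4a, C5 (H), C6 (OMe), C7 (O), C8 (O), C8a; ring B = C1, C2, C3, C4, C4a, C8a. The pendant ring is the 4-oxygenated 3-methoxyphenyl group on C1. Compound numbers 1 to 18 are those of the steps and of the compound list.

Remark on the chemistry: 10, 11, 12, 13 and 15 are racemates; their names carry "rac" and their SMILES show the enantiomer that is carried on to 18. Compounds 1, 3, 6 and 14, dichlorodiphenylmethane and benzyl bromide are assumed to be commercial.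

## The problem

Compound 18 is an aryltetralin cyclolignan: a cyclohexene ring B fused to ring A, which is substituted at every position but C5 (6-OMe, 7-OH, 8-OH), with a guaiacyl ring on C1 and hydroxymethyl groups on C2 and C3. The three contiguous stereocentres are all trans, (1S,2R,3R), and none of them sits next to a heteroatom through which it could be introduced by a standard asymmetric oxidation or reduction. They are not independent. C2 is the pivot: a ring closure at C1 beside an existing C2 substituent gives the 1,2-trans arrangement, and C3 can be equilibrated to the 2,3-trans arrangement while it carries a carbonyl group, whereas C1 and C2 cannot be corrected once made. The absolute problem therefore comes down to one centre, C2, or to a separation of enantiomers. Ring A offers two free carbons ortho to the C4 side chain, C5 and C8a, and the C1–C8a bond must form at the one beside the C8 oxygen. The 6-methoxy-7,8-catechol is oxidised by air and by one-electron oxidants, and the guaiacyl phenol para to C1 can be oxidised to a quinone methide that would erase C1. A free C2 hydroxymethyl group also closes a lactone onto a C3 carboxyl, which then settles in the cis-fused, wrong 2,3-relation, so the phenols must be masked throughout and released last without acid or oxidant. A short synthesis is possible because C2–C3 is the 8–8' link of two C6C3 units, C1 is benzylic to a para-oxygenated ring, and C8a lies para to the C6 methoxy group. A radical at C3 that adds to a C1=C2 styrene double bond leaves at C1 a radical, or after oxidation a cation, placed for six-membered closure onto C8a.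

## Retrosynthesis

**18 from 17.** The last cut removes only protecting groups: the benzyl ether on the pendant phenol, the benzyl ether on the C2 hydroxymethyl group, and the diphenylmethylene ketal across the C7 and C8 oxygens. All three are benzylic C–O bonds, so one hydrogenolysis frees 18 under neutral, reductive conditions, which suits the air-sensitive methoxycatechol. Acid-labile or fluoride-labile groups would need extra steps and expose the free catechol to work-ups. The forward step must only leave the C1–aryl bonds alone, which carry no heteroatom.

**17 from 16, and 16 from 13 and 14.** The C3 hydroxymethyl group is traced to a C3 acyl group, and the acyl group is used to secure the absolute configuration. In the ring-forming step, C2 is created by an intermolecular radical addition in which the radical carbon itself ends up non-stereogenic. A chiral Lewis acid complex on that radical (for example Mg(ClO4)2 with a bis(oxazoline) ligand) would have to distinguish the faces of the incoming alkene at a distance, in acetic acid that would strip it from the malonate. That is not a basis to build on. The annulation is therefore used for bond construction and relative configuration, and the enantiomers are parted as covalent diastereomers. Racemic acid 13 is joined to the oxazolidinone 14, the (1S,2R,3R) imide 16 is separated, and its reductive cleavage is the very reduction that makes the C3 hydroxymethyl group of 17. The cost is one hydrolysis and one acylation beyond a direct ester reduction, and half of the material. The forward chemistry must deliver two separable imides.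

**13 from 12, 11 and 10.** Adding a second ester to C3 (the reverse of a Krapcho dealkoxycarbonylation) turns C3 into the central carbon of a malonate, 10. That removes the C3 stereocentre from the ring-forming step and gives C3 the acidity needed to generate a radical. In the forward direction C3 is re-formed as an epimer mixture (11) and set trans by equilibration of the ester 12 before hydrolysis to 13. This is why the C2 oxygen is carried as a benzyl ether and not as an ester: an ester would be cleaved by methoxide, and the freed alcohol would lactonise onto C3 and drive the system to the cis-fused lactone.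

**10 from 5 and 9.** This is the key disconnection: C2–C3 and C1–C8a are cut together. Cutting C1–C2, or C4–C4a, or C1–C8a with C4–C4a each leaves a precursor whose stereocentres or diaryl carbon must first be assembled in a linear sequence. Only this pair of cuts divides 10 into two halves of equal size, each a C6C3 unit: the ring A benzylmalonate 5 and the coniferyl-type alkene 9. Using a malonate as one partner makes the cross-coupling unambiguous, because only 5 can be oxidised to a carbon radical and product 10, without a malonate hydrogen, cannot be oxidised again. The forward reaction has three requirements: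

- The radical must add at C2 of 9, which is secured by the benzylic, para-alkoxy stabilised radical that results at C1.
- Closure must give the 1,2-trans ring.
- Closure must occur at C8a and not at C5.

Blocking C5 with a halogen would settle the third point, but the halogen cannot be placed there directly. Electrophilic halogenation of 1 or its ethers is expected at the other free carbon, para to the methoxy group, which is the future C8a. That preference is therefore used instead of opposed. C8a is para to the C6 methoxy group, and the C7 and C8 oxygens are tied back in a five-membered ketal so that the C8 oxygen does not shield C8a. Closure at C5 would force the methoxy group, already flanked by the C7 oxygen, out of conjugation.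

**5 from 4, and 4 from 2 and 3; 2 from 1.** The C3–C4 bond is cut to the aldehyde 2 and dimethyl malonate 3 through the arylidene malonate 4 (Knoevenagel condensation, then conjugate reduction). The neighbouring option, alkylating 3 with a ring A benzyl halide, costs one more step, risks double alkylation, and passes through a labile electron-rich benzyl halide. Aldehyde 2 is the ketal of 5-hydroxyvanillin 1. Only the adjacent 3,4-hydroxyl pair of 1 can form the ring, so the protection needs no selectivity.

**9 from 8, 7 and 6.** The alkene partner is coniferyl alcohol with both oxygens benzylated. It is cut at the two O–benzyl bonds and at the oxidation level of C9 back to ferulic acid 6: double benzylation gives 7, ester reduction gives 8, and etherification gives 9. The E double bond of 6 is carried through unchanged. The sequence must only avoid acid, which ionises cinnamyl-type alcohols.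

## Roads not taken

**Alternative 1:** The cut is C4–C4a. In the forward step KOtBu deprotonates the free C7 phenol of the acyclic tosylate A2, and the phenoxide carbon para to oxygen, C4a, displaces the C4 tosylate in a 6-exo closure. The dienone then tautomerises to the tetralin A1.
- Merits: the ring closure touches none of the stereocentres, so all three can be set beforehand by acyclic asymmetric methods and A1 is obtained as one enantiomer without any separation. The site of closure is certain because C4a is the only unsubstituted carbon ortho or para to the phenoxide oxygen.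
- Weak points: A2 contains the diarylmethine C1, a carbon bearing two electron-rich aryl groups, which must be made enantioselectively in an open chain with C2 and C3 set relative to it. That is a long linear sequence. The C7 and C8 oxygens must be told apart (C7 free, C8 benzylated), a protecting-group problem that the ketal of the chosen route avoids. Carbon alkylation of a phenoxide with loss of aromaticity competes with intermolecular O-alkylation and with elimination of the primary tosylate under KOtBu.
- Comparison: Alternative 1 is better in absolute stereocontrol and in certainty of the closure site. The chosen plan sets against this its convergence (two C–C bonds and ring B in one step from two three-step fragments), and pays by discarding the unwanted enantiomer at step 10.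

**Alternative 2:** The cuts are C1–C8a and C4–C4a. The forward step is a Diels–Alder reaction in which the quinone A4 acts as dienophile through its unsubstituted C=C toward the diene A5. Double enolisation then restores ring A and gives the dihydronaphthalene catechol A3.
- Merits: on paper this is the most convergent ring construction. Ring A arrives with its three oxygens in place and needs no phenol protection.
- Weak points: ortho-quinones dimerise and usually react as carbodienes or heterodienes, not as dienophiles. The regiochemistry that must join the aryl-bearing diene terminus to the future C8a is not secured by the methoxy group. Enantioselective catalysis with an ortho-quinone dienophile is not established, and C1 is the only stereocentre formed. That centre is doubly activated in a 1,4-dihydronaphthalene bearing a free catechol, which is prone to aromatise. Most seriously, A3 lacks the C2 hydroxymethyl carbon, so a carbon must still be added to the C2=C3 alkene with control of two more stereocentres.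
- Comparison: Alternative 2 forms ring B in fewer operations and is better in protecting-group economy. The chosen plan sets against this that its key step delivers every carbon of 18 and the 1,2-relative configuration, from partners that are stable and easy to make.

**Alternative 3:** The cut is C1–C2. In the forward step a diarylprolinol silyl ether converts the aldehyde of the quinone methide A7 into an enamine. Its C2 adds 1,6 to the quinone methide carbon C1 in a 6-exo closure and rearomatises the pendant ring to the free phenol of A6.
- Merits: C1 and C2 are formed under catalyst control, the C2 aldehyde is one reduction from the hydroxymethyl group, and the pendant phenol is unmasked in the same step. Amine-catalysed 1,6-additions to para-quinone methides are a known reaction type.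
- Weak points: the C3 stereocentre must be made enantioselectively beforehand, and the C1–C8a diaryl bond must be built beside the C8 oxygen in the same linear sequence. The guaiacyl-type quinone methide of A7 has no stabilising flanking groups, so it must be generated in the flask in the presence of a secondary amine that can itself add to it. The catalyst and the C3 centre may be matched or mismatched.
- Comparison: Alternative 3 is the better plan for absolute stereocontrol at C1 and C2 and has no question about the closure site. The chosen plan sets against this robust intermediates, much shorter fragment syntheses, and a ring closure that needs no quinone methide. Its price is the separation of enantiomers.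

Key step: step 7

## Route

Step 1
Reactants: 1 3,4-dihydroxy-5-methoxybenzaldehyde (5-hydroxyvanillin)
Product: 2 7-methoxy-2,2-diphenyl-1,3-benzodioxole-5-carbaldehyde
Conditions: Ph2CCl2, Ph2O, 175 °C
Reagents that add atoms: dichlorodiphenylmethane, ClC(Cl)(c1ccccc1)c1ccccc1
Why: Ketalisation by double nucleophilic substitution of the gem-dichloride by the two adjacent phenols; only the catechol pair can close the five-membered ring, so there is no regiochemical question, and the aldehyde is inert.

Step 2
Reactants: 2 7-methoxy-2,2-diphenyl-1,3-benzodioxole-5-carbaldehyde; 3 dimethyl malonate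
Product: 4 dimethyl 2-[(7-methoxy-2,2-diphenyl-1,3-benzodioxol-5-yl)methylidene]malonate
Conditions: piperidine (cat.), AcOH (cat.), toluene, reflux, azeotropic removal of water
Reagents that add atoms: none
Why: Knoevenagel condensation; 2 has no enolisable position and the ketal is stable to the weakly basic medium.

Step 3
Reactants: 4 dimethyl 2-[(7-methoxy-2,2-diphenyl-1,3-benzodioxol-5-yl)methylidene]malonate
Product: 5 dimethyl 2-[(7-methoxy-2,2-diphenyl-1,3-benzodioxol-5-yl)methyl]malonate
Conditions: NaBH4, MeOH/THF, 0 °C
Reagents that add atoms: none
Why: Conjugate (1,4) hydride reduction of an arylidene malonate; the ester groups and the ketal are not attacked at 0 °C, and the sequence avoids a labile benzyl halide and double alkylation of 3.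

Step 4
Reactants: 6 (E)-ferulic acid
Product: 7 benzyl (E)-3-[4-(benzyloxy)-3-methoxyphenyl]prop-2-enoate
Conditions: BnBr, K2CO3, DMF, 60 °C
Reagents that add atoms: benzyl bromide, BrCc1ccccc1
Why: Williamson ether synthesis at the phenoxide and O-alkylation of the carboxylate in one operation; the E alkene is not affected.

Step 5
Reactants: 7 benzyl (E)-3-[4-(benzyloxy)-3-methoxyphenyl]prop-2-enoate
Product: 8 (E)-3-[4-(benzyloxy)-3-methoxyphenyl]prop-2-en-1-ol (4-O-benzylconiferyl alcohol)
Conditions: i-Bu2AlH, CH2Cl2, −78 °C; aq. potassium sodium tartrate
Reagents that add atoms: none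
Why: 1,2-Reduction of the conjugated ester by the aluminium hydride at low temperature gives the allylic alcohol without touching the alkene or the aryl benzyl ether.

Step 6
Reactants: 8 (E)-3-[4-(benzyloxy)-3-methoxyphenyl]prop-2-en-1-ol
Product: 9 1-(benzyloxy)-4-[(E)-3-(benzyloxy)prop-1-enyl]-2-methoxybenzene (coniferyl alcohol dibenzyl ether)
Conditions: NaH, BnBr, Bu4NI (cat.), THF, 0 °C to rt
Reagents that add atoms: benzyl bromide, BrCc1ccccc1
Why: Williamson ether synthesis of the primary allylic alkoxide; an ether is chosen at this oxygen so that the later methoxide treatment cannot free the alcohol and close a lactone onto C3.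

Step 7
Reactants: 5 dimethyl 2-[(7-methoxy-2,2-diphenyl-1,3-benzodioxol-5-yl)methyl]malonate; 9 1-(benzyloxy)-4-[(E)-3-(benzyloxy)prop-1-enyl]-2-methoxybenzene (1.5 equiv)
Product: 10 dimethyl rac-(1S,2R)-1-[4-(benzyloxy)-3-methoxyphenyl]-2-(benzyloxymethyl)-6-methoxy-7,8-(diphenylmethylenedioxy)tetralin-3,3-dicarboxylate (1,2-trans)
Conditions: Mn(OAc)3·2H2O (2.2 equiv), Cu(OAc)2·H2O (0.2 equiv), NaOAc, AcOH, 60 °C, argon
Reagents that add atoms: none
Why: Mn(OAc)3, a one-electron oxidant of trivalent manganese, oxidises the acetate-assisted enol of 5 to an electrophilic tertiary malonyl radical at C3, which adds to the electron-rich alkene of 9 at C2 because only this regiochemistry gives a benzylic C1 radical stabilised by the para-benzyloxy group. Cu(OAc)2 oxidises that radical to the para-alkoxybenzyl cation (divalent copper is regenerated by Mn(OAc)3), the cation alkylates ring A and a proton is lost; the closest known reaction type is the Mn(OAc)3-mediated annulation of benzylmalonates with alkenes to tetralins, here with a radical–polar crossover before ring closure. Ring B closes in a six-membered Friedel–Crafts mode at the ortho carbon, 6-endo with respect to the C4a=C8a bond. C2 is created in the intermolecular addition without facial bias, so 10 is racemic; C1 is set relative to C2 in the ring closure, where a chair-like transition state with the C1 aryl group and the C2 benzyloxymethyl group both pseudo-equatorial gives the 1,2-trans isomer. The step needs closure at C8a and not at C5: C8a is para to the C6 methoxy group, which stays coplanar and donating only while its methyl points toward C5, and the ketal holds the C8 oxygen away from the reacting carbon, whereas closure at C5 would force the methoxy group out of plane. Product 10 has no malonate hydrogen and is inert to further oxidation, and a benzylic acetate formed by capture of the cation can reionise in warm acetic acid.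

Step 8
Reactants: 10 dimethyl rac-(1S,2R)-1-[4-(benzyloxy)-3-methoxyphenyl]-2-(benzyloxymethyl)-6-methoxy-7,8-(diphenylmethylenedioxy)tetralin-3,3-dicarboxylate
Product: 11 methyl rac-(1S,2R)-1-[4-(benzyloxy)-3-methoxyphenyl]-2-(benzyloxymethyl)-6-methoxy-7,8-(diphenylmethylenedioxy)tetralin-3-carboxylate (both C3 epimers)
Conditions: LiCl, H2O, DMSO, 155 °C
Reagents that add atoms: none
Why: Krapcho dealkoxycarbonylation: chloride demethylates one ester by SN2 attack, the carboxylate loses CO2 and water protonates the ester enolate; benzyl ethers and ketal are stable to this neutral medium, and C3 forms as an epimer mixture that the next step corrects.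

Step 9
Reactants: 11 methyl rac-(1S,2R)-1-[4-(benzyloxy)-3-methoxyphenyl]-2-(benzyloxymethyl)-6-methoxy-7,8-(diphenylmethylenedioxy)tetralin-3-carboxylate (both C3 epimers)
Product: 13 rac-(1S,2R,3R)-1-[4-(benzyloxy)-3-methoxyphenyl]-2-(benzyloxymethyl)-6-methoxy-7,8-(diphenylmethylenedioxy)tetralin-3-carboxylic acid (all-trans), via all-trans methyl ester 12 (not isolated)
Conditions: NaOMe (0.3 equiv), MeOH, reflux; then aq. NaOH, reflux; then aq. HCl
Reagents that add atoms: sodium hydroxide, [Na+].[OH-] (its oxygen becomes the carboxyl OH oxygen)
Why: Base-mediated epimerisation through the ester enolate, then saponification: under methoxide C3 equilibrates to the all-trans ester 12, in which aryl, benzyloxymethyl and ester groups are all pseudo-equatorial on the half-chair (the tied-back C8 oxygen puts little peri strain on the C1 aryl group), and hydroxide then hydrolyses the ester without further change at C3. The ether at the C2 side chain rules out lactonisation.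

Step 10
Reactants: 13 rac-(1S,2R,3R)-1-[4-(benzyloxy)-3-methoxyphenyl]-2-(benzyloxymethyl)-6-methoxy-7,8-(diphenylmethylenedioxy)tetralin-3-carboxylic acid; 14 (S)-4-benzyloxazolidin-2-one
Product: 16 (4S)-4-benzyl-3-{[(1S,2R,3R)-1-[4-(benzyloxy)-3-methoxyphenyl]-2-(benzyloxymethyl)-6-methoxy-7,8-(diphenylmethylenedioxy)tetralin-3-yl]carbonyl}oxazolidin-2-one, via mixed pivalic anhydride 15 (not isolated)
Conditions: t-BuCOCl, Et3N, THF, −20 °C; then lithium salt of 14 (n-BuLi), THF, −78 to 0 °C; separation of the two diastereomers on silica
Reagents that add atoms: pivaloyl chloride, CC(C)(C)C(Cl)=O (its atoms stay only in intermediate 15)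
Why: N-Acylation of a lithiated oxazolidinone by a mixed anhydride, with attack at the less hindered, non-pivaloyl carbonyl; no stereocentre is made. Racemic 13 and enantiopure 14 give two diastereomeric imides in equal amounts, and the (1S,2R,3R) isomer 16 is separated by chromatography or crystallisation and its configuration assigned by X-ray analysis: a resolution through covalent diastereomers.

Step 11
Reactants: 16 (4S)-4-benzyl-3-{[(1S,2R,3R)-1-[4-(benzyloxy)-3-methoxyphenyl]-2-(benzyloxymethyl)-6-methoxy-7,8-(diphenylmethylenedioxy)tetralin-3-yl]carbonyl}oxazolidin-2-one
Product: 17 [(1S,2R,3R)-1-[4-(benzyloxy)-3-methoxyphenyl]-2-(benzyloxymethyl)-6-methoxy-7,8-(diphenylmethylenedioxy)tetralin-3-yl]methanol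
Conditions: LiBH4, MeOH (1 equiv), THF, 0 °C
Reagents that add atoms: none
Why: Reductive cleavage of the N-acyloxazolidinone by hydride attack at the exocyclic carbonyl gives the primary alcohol and returns 14; C3 is not enolised under these conditions, and benzyl ethers and ketal are inert.

Step 12
Reactants: 17 [(1S,2R,3R)-1-[4-(benzyloxy)-3-methoxyphenyl]-2-(benzyloxymethyl)-6-methoxy-7,8-(diphenylmethylenedioxy)tetralin-3-yl]methanol
Product: 18 (1S,2R,3R)-1-(4-hydroxy-3-methoxyphenyl)-2,3-bis(hydroxymethyl)-6-methoxytetralin-7,8-diol (CNP0219328.1)
Conditions: H2 (1 atm), Pd(OH)2/C, THF/MeOH, rt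
Reagents that add atoms: none
Why: Catalytic hydrogenolysis cleaves the aryl benzyl ether, the alkyl benzyl ether and both benzylic C–O bonds of the diphenylmethylene ketal in one operation; the stereocentres carry no heteroatom and are untouched, and the neutral, reductive medium protects the methoxycatechol, which is worked up under argon.

## Compound list

1 | 3,4-dihydroxy-5-methoxybenzaldehyde (5-hydroxyvanillin) | COc1cc(C=O)cc(O)c1O | starting material
2 | 7-methoxy-2,2-diphenyl-1,3-benzodioxole-5-carbaldehyde | COc1cc(C=O)cc2OC(c3ccccc3)(c3ccccc3)Oc12 | intermediate
3 | dimethyl malonate | COC(=O)CC(=O)OC | starting material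
4 | dimethyl 2-[(7-methoxy-2,2-diphenyl-1,3-benzodioxol-5-yl)methylidene]malonate | COC(=O)C(=Cc1cc(OC)c2OC(c3ccccc3)(c3ccccc3)Oc2c1)C(=O)OC | intermediate
5 | dimethyl 2-[(7-methoxy-2,2-diphenyl-1,3-benzodioxol-5-yl)methyl]malonate | COC(=O)C(Cc1cc(OC)c2OC(c3ccccc3)(c3ccccc3)Oc2c1)C(=O)OC | intermediate
6 | (E)-ferulic acid | COc1cc(/C=C/C(O)=O)ccc1O | starting material
7 | benzyl (E)-3-[4-(benzyloxy)-3-methoxyphenyl]prop-2-enoate | COc1cc(/C=C/C(=O)OCc2ccccc2)ccc1OCc1ccccc1 | intermediate
8 | (E)-3-[4-(benzyloxy)-3-methoxyphenyl]prop-2-en-1-ol | COc1cc(/C=C/CO)ccc1OCc1ccccc1 | intermediate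
9 | 1-(benzyloxy)-4-[(E)-3-(benzyloxy)prop-1-enyl]-2-methoxybenzene | COc1cc(/C=C/COCc2ccccc2)ccc1OCc1ccccc1 | intermediate
10 | dimethyl rac-(1S,2R)-1-[4-(benzyloxy)-3-methoxyphenyl]-2-(benzyloxymethyl)-6-methoxy-7,8-(diphenylmethylenedioxy)tetralin-3,3-dicarboxylate (racemate, 1,2-trans) | COc1cc([C@H]2c3c(cc(OC)c4OC(c5ccccc5)(c5ccccc5)Oc34)CC(C(=O)OC)(C(=O)OC)[C@@H]2COCc2ccccc2)ccc1OCc1ccccc1 | intermediate
11 | methyl rac-(1S,2R)-1-[4-(benzyloxy)-3-methoxyphenyl]-2-(benzyloxymethyl)-6-methoxy-7,8-(diphenylmethylenedioxy)tetralin-3-carboxylate (racemate, both C3 epimers) | COc1cc([C@H]2c3c(cc(OC)c4OC(c5ccccc5)(c5ccccc5)Oc34)CC(C(=O)OC)[C@@H]2COCc2ccccc2)ccc1OCc1ccccc1 | intermediate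
12 | methyl rac-(1S,2R,3R)-1-[4-(benzyloxy)-3-methoxyphenyl]-2-(benzyloxymethyl)-6-methoxy-7,8-(diphenylmethylenedioxy)tetralin-3-carboxylate (racemate, all-trans) | COc1cc([C@H]2c3c(cc(OC)c4OC(c5ccccc5)(c5ccccc5)Oc34)C[C@@H](C(=O)OC)[C@@H]2COCc2ccccc2)ccc1OCc1ccccc1 | intermediate
13 | rac-(1S,2R,3R)-1-[4-(benzyloxy)-3-methoxyphenyl]-2-(benzyloxymethyl)-6-methoxy-7,8-(diphenylmethylenedioxy)tetralin-3-carboxylic acid (racemate, all-trans) | COc1cc([C@H]2c3c(cc(OC)c4OC(c5ccccc5)(c5ccccc5)Oc34)C[C@@H](C(O)=O)[C@@H]2COCc2ccccc2)ccc1OCc1ccccc1 | intermediate
14 | (S)-4-benzyloxazolidin-2-one | O=C1OC[C@H](Cc2ccccc2)N1 | starting material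
15 | mixed anhydride of acid 13 and pivalic acid (racemate) | COc1cc([C@H]2c3c(cc(OC)c4OC(c5ccccc5)(c5ccccc5)Oc34)C[C@@H](C(=O)OC(=O)C(C)(C)C)[C@@H]2COCc2ccccc2)ccc1OCc1ccccc1 | intermediate
16 | (4S)-4-benzyl-3-{[(1S,2R,3R)-1-[4-(benzyloxy)-3-methoxyphenyl]-2-(benzyloxymethyl)-6-methoxy-7,8-(diphenylmethylenedioxy)tetralin-3-yl]carbonyl}oxazolidin-2-one | COc1cc([C@H]2c3c(cc(OC)c4OC(c5ccccc5)(c5ccccc5)Oc34)C[C@@H](C(=O)N4[C@@H](Cc5ccccc5)COC4=O)[C@@H]2COCc2ccccc2)ccc1OCc1ccccc1 | intermediate
17 | [(1S,2R,3R)-1-[4-(benzyloxy)-3-methoxyphenyl]-2-(benzyloxymethyl)-6-methoxy-7,8-(diphenylmethylenedioxy)tetralin-3-yl]methanol | COc1cc([C@H]2c3c(cc(OC)c4OC(c5ccccc5)(c5ccccc5)Oc34)C[C@@H](CO)[C@@H]2COCc2ccccc2)ccc1OCc1ccccc1 | intermediate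
18 | (1S,2R,3R)-1-(4-hydroxy-3-methoxyphenyl)-2,3-bis(hydroxymethyl)-6-methoxytetralin-7,8-diol | COc1cc([C@H]2c3c(cc(OC)c(O)c3O)C[C@@H](CO)[C@@H]2CO)ccc1O | target

## Step count and least certain steps

Total step count: 12. Longest linear sequence: 9 steps (steps 1, 2, 3, 7, 8, 9, 10, 11, 12; the branch through steps 4, 5, 6 is equally long).

**Step 7 (key step).** Four processes are the most likely to go wrong:
- The C1 cation may be captured faster than it closes the ring: by a malonate ester oxygen (lactonisation with loss of a methyl group), by acetate, or by loss of a proton to an alkene.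
- Part of the closure may occur at C5.
- Slow enolisation of the tertiary malonate may leave the oxidant time to degrade the electron-rich alkene.
- The ketal may be lost in warm aqueous acetic acid.

All four stem from running a strong oxidant and an acid together with a long-lived cation. The fallback sets out from 5 and 9 and comes back at 10. It separates radical generation from ring closure and uses neither oxidant nor acid. Malonate 5 is deprotonated with NaH and brominated with N-bromosuccinimide to dimethyl 2-bromo-2-[(7-methoxy-2,2-diphenyl-1,3-benzodioxol-5-yl)methyl]malonate F1. Atom-transfer radical addition of F1 to 9 under visible-light photoredox catalysis (Ru(bpy)3Cl2, blue light, DMF) gives the benzylic bromide adduct dimethyl 2-{1-[4-(benzyloxy)-3-methoxyphenyl]-1-bromo-3-(benzyloxy)propan-2-yl}-2-[(7-methoxy-2,2-diphenyl-1,3-benzodioxol-5-yl)methyl]malonate F2. Ionisation of F2 with ZnBr2 and 2,6-di-tert-butylpyridine in CH2Cl2 at low temperature then closes ring B by Friedel–Crafts alkylation to 10.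

**Step 10.** Separation of the two imides may be incomplete, because they differ only in the relation between the auxiliary and a fairly distant tetralin. Partial epimerisation at C3 through a ketene from the mixed anhydride would add further isomers. The fallback sets out from 13 and comes back at 17. Acid 13 is reduced with LiAlH4 to the racemic alcohol rac-[(1S,2R,3R)-1-[4-(benzyloxy)-3-methoxyphenyl]-2-(benzyloxymethyl)-6-methoxy-7,8-(diphenylmethylenedioxy)tetralin-3-yl]methanol F3. The enantiomers of F3 are then parted by preparative chromatography on a chiral stationary phase (cellulose tris(3,5-dimethylphenylcarbamate)), and the (1S,2R,3R) enantiomer is 17.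

**Step 9.** The equilibrium at C3 may not lie far enough on the trans side if the C1 aryl group turns pseudo-axial, and hydrolysis may begin before equilibrium is reached. The fallback sets out from 11 and comes back at 17, moving the equilibration to the aldehyde level, where enolisation needs only a mild amine base. Ester 11 is reduced with i-Bu2AlH at −78 °C to the aldehyde, which is equilibrated with DBU in CH2Cl2 to the all-trans aldehyde rac-(1S,2R,3R)-1-[4-(benzyloxy)-3-methoxyphenyl]-2-(benzyloxymethyl)-6-methoxy-7,8-(diphenylmethylenedioxy)tetralin-3-carbaldehyde F4. NaBH4 reduction of F4 gives the racemic alcohol F3, from which any cis epimer is removed as a diastereomer on silica, and resolution of F3 on the chiral stationary phase described above gives 17.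

**Step 12.** Hydrogenolysis of the hindered diphenylmethylene ketal may lag behind that of the benzyl ethers, and the freed methoxycatechol may oxidise in air during a prolonged reaction or work-up. The fallback sets out from 17 and comes back at 18, removing the ketal by hydrolysis first. Heating 17 in 80% aqueous AcOH at 90 °C gives the catechol (1S,2R,3R)-1-[4-(benzyloxy)-3-methoxyphenyl]-2-(benzyloxymethyl)-3-(hydroxymethyl)-6-methoxytetralin-7,8-diol F5. Brief hydrogenolysis of F5 (H2, Pd/C, MeOH) then removes the two benzyl ethers to give 18.

## Further compounds

F1 | step 7 | dimethyl 2-bromo-2-[(7-methoxy-2,2-diphenyl-1,3-benzodioxol-5-yl)methyl]malonate | COC(=O)C(Br)(Cc1cc(OC)c2OC(c3ccccc3)(c3ccccc3)Oc2c1)C(=O)OC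
F2 | step 7 | dimethyl 2-{1-[4-(benzyloxy)-3-methoxyphenyl]-1-bromo-3-(benzyloxy)propan-2-yl}-2-[(7-methoxy-2,2-diphenyl-1,3-benzodioxol-5-yl)methyl]malonate (mixture of stereoisomers) | COc1cc(C(Br)C(COCc2ccccc2)C(Cc2cc(OC)c3OC(c4ccccc4)(c4ccccc4)Oc3c2)(C(=O)OC)C(=O)OC)ccc1OCc1ccccc1
F3 | step 10 | rac-[(1S,2R,3R)-1-[4-(benzyloxy)-3-methoxyphenyl]-2-(benzyloxymethyl)-6-methoxy-7,8-(diphenylmethylenedioxy)tetralin-3-yl]methanol (racemate of 17; one enantiomer drawn) | COc1cc([C@H]2c3c(cc(OC)c4OC(c5ccccc5)(c5ccccc5)Oc34)C[C@@H](CO)[C@@H]2COCc2ccccc2)ccc1OCc1ccccc1
F4 | step 9 | rac-(1S,2R,3R)-1-[4-(benzyloxy)-3-methoxyphenyl]-2-(benzyloxymethyl)-6-methoxy-7,8-(diphenylmethylenedioxy)tetralin-3-carbaldehyde (racemate; one enantiomer drawn) | COc1cc([C@H]2c3c(cc(OC)c4OC(c5ccccc5)(c5ccccc5)Oc34)C[C@@H](C=O)[C@@H]2COCc2ccccc2)ccc1OCc1ccccc1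
F5 | step 12 | (1S,2R,3R)-1-[4-(benzyloxy)-3-methoxyphenyl]-2-(benzyloxymethyl)-3-(hydroxymethyl)-6-methoxytetralin-7,8-diol | COc1cc([C@H]2c3c(cc(OC)c(O)c3O)C[C@@H](CO)[C@@H]2COCc2ccccc2)ccc1OCc1ccccc1
A1 | alternative 1 | all-trans 1-[4-(benzyloxy)-3-methoxyphenyl]-8-(benzyloxy)-2,3-bis(benzyloxymethyl)-6-methoxytetralin-7-ol | COc1cc([C@H]2c3c(cc(OC)c(O)c3OCc3ccccc3)C[C@@H](COCc3ccccc3)[C@@H]2COCc4ccccc4)ccc1OCc1ccccc1
A2 | alternative 1 | acyclic C4 tosylate: 4-[2-(benzyloxy)-3-hydroxy-4-methoxyphenyl]-4-[4-(benzyloxy)-3-methoxyphenyl]-2,3-bis(benzyloxymethyl)butyl 4-methylbenzenesulfonate, configured as in A1 | COc1cc([C@H]([C@@H](COCc2ccccc2)[C@H](COCc2ccccc2)COS(=O)(=O)c2ccc(C)cc2)c2ccc(OC)c(O)c2OCc2ccccc2)ccc1OCc1ccccc1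
A3 | alternative 2 | (1S)-1-[4-(benzyloxy)-3-methoxyphenyl]-3-[(tert-butyldimethylsilyloxy)methyl]-6-methoxy-1,4-dihydronaphthalene-7,8-diol | COc1cc([C@@H]2C=C(CO[Si](C)(C)C(C)(C)C)Cc3cc(OC)c(O)c(O)c32)ccc1OCc1ccccc1
A4 | alternative 2 | 3-methoxy-1,2-benzoquinone | COC1=CC=CC(=O)C1=O
A5 | alternative 2 | (E)-1-[4-(benzyloxy)-3-methoxyphenyl]-3-[(tert-butyldimethylsilyloxy)methyl]buta-1,3-diene | COc1cc(/C=C/C(=C)CO[Si](C)(C)C(C)(C)C)ccc1OCc1ccccc1
A6 | alternative 3 | all-trans 7-(benzyloxy)-3-(benzyloxymethyl)-1-(4-hydroxy-3-methoxyphenyl)-6-methoxy-8-(methoxymethoxy)tetralin-2-carbaldehyde | COc1cc([C@H]2c3c(cc(OC)c(OCc4ccccc4)c3OCOC)C[C@@H](COCc3ccccc3)[C@@H]2C=O)ccc1O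
A7 | alternative 3 | quinone methide aldehyde: 4-{4-(benzyloxy)-5-methoxy-3-(methoxymethoxy)-2-[(3-methoxy-4-oxocyclohexa-2,5-dien-1-ylidene)methyl]phenyl}-3-(benzyloxymethyl)butanal, C3 configured as in A6 | COC1=CC(=Cc2c(C[C@@H](COCc3ccccc3)CC=O)cc(OC)c(OCc3ccccc3)c2OCOC)C=CC1=O
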